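## Retrosynthetic overview

1. The last bond made is the ketone carbon–alkenyl carbon bond of the cross-conjugated dienone. An acylzirconocene chloride (an unmasked acyl anion built from (4S)-4-methylhex-2-yne, Cp2Zr(H)Cl and CO) is coupled under palladium catalysis with the alkenyl iodide of the complete pyranone–triene fragment.
2. The pyranone–triene alkenyl iodide comes from a lateral (vinylogous) aldol/elimination between 6-ethyl-4-hydroxy-3,5-dimethylpyran-2-one and (2E,4S,5E)-6-iodo-2,4-dimethylhepta-2,5-dienal.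
3. The dienal comes from a Wittig reaction on an α-chiral aldehyde, itself made by hydrozirconation/iodination and glycol cleavage of an alkynyl diol. The skipped-diene stereocentre is set by Sharpless epoxidation of (E)-but-2-en-1-ol and alkynylalane opening with inversion.
4. The sec-butyl stereocentre is taken from (2S)-2-methylbutan-1-ol (oxidation, Corey–Fuchs, methylation).
5. Ring order: the pyranone, the only ring of the target, is closed early on a small fragment (step 6) before any fragment union; the epoxide and dioxolane rings are temporary.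

Assumption: in SMILES the cyclopentadienyl ligands on zirconium are written as sigma-bonded C5H5 rings, and locants in names follow the numbering of each individual compound.

## Route

Step 1
Reactants: 1 (E)-but-2-en-1-ol
Product: 2 [(2R,3R)-3-methyloxiran-2-yl]methanol
Conditions: Ti(OiPr)4 (5 mol %), D-(−)-diisopropyl tartrate (6 mol %), t-BuOOH, 4 Å MS, CH2Cl2, −20 °C
Reagents that add atoms: tert-butyl hydroperoxide, CC(C)(C)OO
Why: Sharpless asymmetric epoxidation, in which the D-tartrate/titanium catalyst delivers oxygen to one face of the E-allylic alcohol and sets both epoxide centres as 2R,3R (about 92–95% ee expected; the minor series ends as a separable diastereomer of the target).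

Step 2
Reactants: 2 [(2R,3R)-3-methyloxiran-2-yl]methanol
Product: 3 (2S,3R)-3-methylhex-4-yne-1,2-diol
Conditions: Et2AlC≡CMe (3 equiv, from MeC≡CLi and Et2AlCl), PhMe/hexane, 0 → 23 °C; aq. potassium sodium tartrate
Reagents that add atoms: diethyl(prop-1-yn-1-yl)alane, CC#C[Al](CC)CC (made in the flask from prop-1-ynyllithium, [Li]C#CC, and Et2AlCl, CC[Al](Cl)CC)
Why: hydroxyl-directed alkynylalane opening of a 2,3-epoxy alcohol, in which the aluminium alkoxide delivers the alkynyl group to C3 by SN2 attack with inversion; this creates the methyl-bearing methine of the future skipped diene in the required sense and leaves a 1,2-diol as a masked aldehyde.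

Step 3
Reactants: 3 (2S,3R)-3-methylhex-4-yne-1,2-diol
Product: 4 (4S)-2,2-dimethyl-4-[(2R)-pent-3-yn-2-yl]-1,3-dioxolane
Conditions: Me2C(OMe)2, PPTS (cat.), CH2Cl2, 23 °C
Reagents that add atoms: 2,2-dimethoxypropane, COC(C)(C)OC
Why: acid-catalysed transacetalisation masks the diol, whose free alkoxides would otherwise misdirect the hydrozirconation; no stereocentre is touched.

Step 4
Reactants: 4 (4S)-2,2-dimethyl-4-[(2R)-pent-3-yn-2-yl]-1,3-dioxolane
Product: 6 (4S)-4-[(2R,3E)-4-iodopent-3-en-2-yl]-2,2-dimethyl-1,3-dioxolane, via alkenylzirconocene chloride 5 (not isolated)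
Conditions: Cp2Zr(H)Cl (1.3 equiv), THF, 23 → 40 °C; I2, −78 → 0 °C
Reagents that add atoms: iodine, II
Why: Schwartz hydrozirconation/iodinolysis, in which syn Zr–H addition equilibrates zirconium onto the methyl-bearing (less hindered) alkyne carbon and C–Zr is converted to C–I with retention, giving the E-2-iodoalkene without touching the stereocentres.

Step 5
Reactants: 6 (4S)-4-[(2R,3E)-4-iodopent-3-en-2-yl]-2,2-dimethyl-1,3-dioxolane
Product: 8 (2E,4S,5E)-6-iodo-2,4-dimethylhepta-2,5-dienal, via iodo aldehyde 7 (not isolated)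
Conditions: H5IO6, EtOAc, 0 → 23 °C; filter through NaHCO3/Na2SO4; Ph3P=C(Me)CHO, PhMe, 60 °C
Reagents that add atoms: 2-(triphenyl-λ5-phosphanylidene)propanal, CC(C=O)=P(c1ccccc1)(c1ccccc1)c1ccccc1
Why: one-pot acetonide hydrolysis/periodate glycol cleavage followed by Wittig olefination with a formyl-stabilised ylide gives the E-trisubstituted enal, and because the α-chiral β,γ-unsaturated aldehyde 7 is trapped without isolation its stereocentre is kept.

Step 6
Reactants: 9 methyl 2-methyl-3-oxopentanoate
Product: 11 6-ethyl-4-hydroxy-3,5-dimethyl-2H-pyran-2-one, via diketo ester 10 (not isolated)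
Conditions: NaH, THF, 0 °C; n-BuLi, 0 °C; EtC(O)N(OMe)Me, 0 → 23 °C; AcOH; DBU, reflux
Reagents that add atoms: N-methoxy-N-methylpropanamide, CCC(=O)N(C)OC
Why: Weiler dianion γ-acylation (Claisen condensation) followed by DBU-promoted enol lactonisation closes the 4-hydroxypyran-2-one, the only ring of the target; no stereocentre is involved.

Step 7
Reactants: 8 (2E,4S,5E)-6-iodo-2,4-dimethylhepta-2,5-dienal; 11 6-ethyl-4-hydroxy-3,5-dimethyl-2H-pyran-2-one
Product: 12 4-hydroxy-6-[(4E,6S,7E)-3-hydroxy-8-iodo-4,6-dimethylnona-4,7-dien-2-yl]-3,5-dimethyl-2H-pyran-2-one (mixture of side-chain C2/C3 diastereomers)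
Conditions: 11 (1.3 equiv), LiN(iPr)2 (2.6 equiv), THF, −78 → −30 °C; 8, −78 °C; AcOH
Reagents that add atoms: none
Why: vinylogous aldol addition of the pyranone dianion (lateral lithiation of the 6-ethyl CH2) to the enal carbonyl; the two new centres form unselectively but are both erased in step 8, and fast 1,2-addition at −78 °C leaves the C6 stereocentre untouched.

Step 8
Reactants: 12 4-hydroxy-6-[(4E,6S,7E)-3-hydroxy-8-iodo-4,6-dimethylnona-4,7-dien-2-yl]-3,5-dimethyl-2H-pyran-2-one
Product: 14 6-[(2E,4E,6S,7E)-8-iodo-4,6-dimethylnona-2,4,7-trien-2-yl]-3,5-dimethyl-2-oxo-2H-pyran-4-yl acetate, via bis-acetate 13 (not isolated)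
Conditions: Ac2O, Et3N, DMAP (cat.), CH2Cl2, 0 → 23 °C; DBU, 0 → 23 °C
Reagents that add atoms: acetic anhydride, CC(=O)OC(C)=O
Why: double O-acetylation followed by base-mediated E1cB-type 1,2-elimination of the allylic acetate through the acidified C–H next to the pyranone gives the conjugated triene as the thermodynamically preferred E isomer (chain anti to the ring); the pyranyl acetate that remains masks the acidic OH for step 11, and the merely allylic C6 stereocentre is not affected.

Step 9
Reactants: 15 (2S)-2-methylbutan-1-ol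
Product: 17 (3S)-1,1-dibromo-3-methylpent-1-ene, via aldehyde 16 (not isolated)
Conditions: PhI(OAc)2, TEMPO (10 mol %), CH2Cl2, 23 °C; then into Ph3P=CBr2 (preformed from CBr4, PPh3, Zn, CH2Cl2), Et3N, 0 → 23 °C
Reagents that add atoms: carbon tetrabromide, BrC(Br)(Br)Br
Why: TEMPO/PhI(OAc)2 oxidation followed in the same flask by Corey–Fuchs (Ramirez) dibromo-olefination, so the volatile and epimerisable aldehyde is never handled and the chiral-pool stereocentre is carried through.

Step 10
Reactants: 17 (3S)-1,1-dibromo-3-methylpent-1-ene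
Product: 19 (4S)-4-methylhex-2-yne, via lithium acetylide 18 (not isolated)
Conditions: n-BuLi (2.1 equiv), THF, −78 → 0 °C; MeI, DMPU, −78 → 23 °C; amine scavenging of alkyl halides, distillation
Reagents that add atoms: iodomethane, CI
Why: Corey–Fuchs alkyne synthesis (bromine–lithium exchange and Fritsch–Buttenberg–Wiechell shift) followed by SN2 C-methylation of the acetylide; the stereocentre is not involved.

Step 11
Reactants: 19 (4S)-4-methylhex-2-yne; 14 6-[(2E,4E,6S,7E)-8-iodo-4,6-dimethylnona-2,4,7-trien-2-yl]-3,5-dimethyl-2-oxo-2H-pyran-4-yl acetate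
Product: 23 4-hydroxy-3,5-dimethyl-6-[(2E,4E,6S,7E,10E,12S)-4,6,8,10,12-pentamethyl-9-oxotetradeca-2,4,7,10-tetraen-2-yl]-2H-pyran-2-one (target CNP0115032.1), via alkenylzirconocene 20 (not isolated), via acylzirconocene 21 (not isolated), via target acetate 22 (not isolated)
Conditions: 19 (1.8 equiv), Cp2Zr(H)Cl, THF, 23 → 40 °C; CO (1 atm), 23 °C; Ar purge; 14, PdCl2(PPh3)2 (10 mol %), THF/PhMe, 23 → 40 °C; morpholine, 0 °C; aq. citric acid
Reagents that add atoms: carbon monoxide, [C-]#[O+]
Why: Proposed new method: syn-hydrozirconation of 19 at the methyl-bearing alkyne carbon and CO insertion with retention give the E-acylzirconocene chloride 21, an unmasked acyl anion, whose acyl group is transferred to the alkenylpalladium iodide formed by oxidative addition of zerovalent palladium into 14, and reductive elimination then gives the dienone with both alkene geometries retained and both stereocentres untouched, before mild aminolysis frees the pyranone OH; the closest known reaction type is the palladium-catalysed ketone synthesis from acylzirconocene chlorides and allylic or benzylic halides or iodonium salts (an acyl-Negishi-type coupling).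

## Compound list

1 | (E)-but-2-en-1-ol | C/C=C/CO | starting material
2 | [(2R,3R)-3-methyloxiran-2-yl]methanol | C[C@H]1O[C@@H]1CO | intermediate
3 | (2S,3R)-3-methylhex-4-yne-1,2-diol | CC#C[C@@H](C)[C@H](O)CO | intermediate
4 | (4S)-2,2-dimethyl-4-[(2R)-pent-3-yn-2-yl]-1,3-dioxolane | CC#C[C@@H](C)[C@H]1COC(C)(C)O1 | intermediate
5 | chlorobis(cyclopentadienyl){(2E,4R)-4-[(4S)-2,2-dimethyl-1,3-dioxolan-4-yl]pent-2-en-2-yl}zirconium | C/C(=C\[C@@H](C)[C@H]1COC(C)(C)O1)[Zr](Cl)(C1C=CC=C1)C1C=CC=C1 | intermediate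
6 | (4S)-4-[(2R,3E)-4-iodopent-3-en-2-yl]-2,2-dimethyl-1,3-dioxolane | C/C(I)=C\[C@@H](C)[C@H]1COC(C)(C)O1 | intermediate
7 | (2R,3E)-4-iodo-2-methylpent-3-enal | C/C(I)=C\[C@@H](C)C=O | intermediate
8 | (2E,4S,5E)-6-iodo-2,4-dimethylhepta-2,5-dienal | C/C(I)=C\[C@@H](C)/C=C(\C)C=O | intermediate
9 | methyl 2-methyl-3-oxopentanoate | CCC(=O)C(C)C(=O)OC | starting material
10 | methyl 2,4-dimethyl-3,5-dioxoheptanoate | CCC(=O)C(C)C(=O)C(C)C(=O)OC | intermediate
11 | 6-ethyl-4-hydroxy-3,5-dimethyl-2H-pyran-2-one | CCc1oc(=O)c(C)c(O)c1C | intermediate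
12 | 4-hydroxy-6-[(4E,6S,7E)-3-hydroxy-8-iodo-4,6-dimethylnona-4,7-dien-2-yl]-3,5-dimethyl-2H-pyran-2-one (side-chain C2/C3 diastereomer mixture) | C/C(I)=C\[C@@H](C)/C=C(\C)C(O)C(C)c1oc(=O)c(C)c(O)c1C | intermediate
13 | (4E,6S,7E)-2-[4-(acetyloxy)-3,5-dimethyl-2-oxo-2H-pyran-6-yl]-8-iodo-4,6-dimethylnona-4,7-dien-3-yl acetate | C/C(I)=C\[C@@H](C)/C=C(\C)C(OC(C)=O)C(C)c1oc(=O)c(C)c(OC(C)=O)c1C | intermediate
14 | 6-[(2E,4E,6S,7E)-8-iodo-4,6-dimethylnona-2,4,7-trien-2-yl]-3,5-dimethyl-2-oxo-2H-pyran-4-yl acetate | C/C(I)=C\[C@@H](C)/C=C(C)/C=C(\C)c1oc(=O)c(C)c(OC(C)=O)c1C | intermediate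
15 | (2S)-2-methylbutan-1-ol | CC[C@H](C)CO | starting material
16 | (2S)-2-methylbutanal | CC[C@H](C)C=O | intermediate
17 | (3S)-1,1-dibromo-3-methylpent-1-ene | CC[C@H](C)C=C(Br)Br | intermediate
18 | [(3S)-3-methylpent-1-yn-1-yl]lithium | CC[C@H](C)C#C[Li] | intermediate
19 | (4S)-4-methylhex-2-yne | CC[C@H](C)C#CC | intermediate
20 | chlorobis(cyclopentadienyl)[(2E,4S)-4-methylhex-2-en-2-yl]zirconium | CC[C@H](C)/C=C(\C)[Zr](Cl)(C1C=CC=C1)C1C=CC=C1 | intermediate
21 | chlorobis(cyclopentadienyl)[(2E,4S)-2,4-dimethylhex-2-enoyl]zirconium | CC[C@H](C)/C=C(\C)C(=O)[Zr](Cl)(C1C=CC=C1)C1C=CC=C1 | intermediate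
22 | 3,5-dimethyl-2-oxo-6-[(2E,4E,6S,7E,10E,12S)-4,6,8,10,12-pentamethyl-9-oxotetradeca-2,4,7,10-tetraen-2-yl]-2H-pyran-4-yl acetate | CC[C@H](C)/C=C(\C)C(=O)/C(C)=C/[C@@H](C)/C=C(C)/C=C(\C)c1oc(=O)c(C)c(OC(C)=O)c1C | intermediate
23 | 4-hydroxy-3,5-dimethyl-6-[(2E,4E,6S,7E,10E,12S)-4,6,8,10,12-pentamethyl-9-oxotetradeca-2,4,7,10-tetraen-2-yl]-2H-pyran-2-one | CC[C@H](C)/C=C(\C)C(=O)/C(C)=C/[C@@H](C)/C=C(C)/C=C(\C)c1oc(=O)c(C)c(O)c1C | target

## Step count and risks

Total step count: 11. Longest linear sequence: 8 steps (steps 1, 2, 3, 4, 5, 7, 8 and 11, from (E)-but-2-en-1-ol); steps 6, 9 and 10 make the two side fragments.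

The three steps most likely to fail:

Step 11 (acyl transfer from zirconium to the alkenylpalladium iodide). Possible failures are slow transmetalation, decarbonylation to a diene, or further acyl addition to the product dienone. The fallback keeps the same bond but makes it by a nickel-catalysed reductive coupling of two electrophiles. Acylzirconocene 21 is cleaved with N-bromosuccinimide to (2E,4S)-2,4-dimethylhex-2-enoyl bromide F1, which is joined to alkenyl iodide 14 using NiCl2(dme), 4,4'-di-tert-butyl-2,2'-bipyridine and Mn in DMA at 0–23 °C. This sets out from 21 and 14 and comes back to the route at acetate 22, which is deacetylated with morpholine as before.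

Step 8 (acetylation/elimination to the E-triene). Possible failures are poor E/Z control, loss of the ring acetate under DBU, or base-induced migration of the skipped double bond. The fallback builds the same alkene by Horner–Wadsworth–Emmons olefination. The dianion of pyranone 11 (LiN(iPr)2) is C-phosphorylated with ClP(O)(OEt)2 to diethyl [1-(4-hydroxy-3,5-dimethyl-2-oxo-2H-pyran-6-yl)ethyl]phosphonate F2. Its dianion (NaN(SiMe3)2, THF, −78 → 0 °C) condenses with dienal 8 to give 4-hydroxy-6-[(2E,4E,6S,7E)-8-iodo-4,6-dimethylnona-2,4,7-trien-2-yl]-3,5-dimethyl-2H-pyran-2-one F3, which is acetylated (Ac2O, pyridine). This sets out from 11 and 8, bypasses 12 and 13, and comes back at 14.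

Step 5 (Wittig on the α-chiral β,γ-unsaturated aldehyde 7). The risk is epimerisation or conjugation of 7 during the warm reaction with the sluggish formyl ylide. The fallback reaches the enal through the ester oxidation level. Aldehyde 7 is trapped at 0–23 °C with the more reactive ylide Ph3P=C(Me)CO2Et to give ethyl (2E,4S,5E)-6-iodo-2,4-dimethylhepta-2,5-dienoate F4. This is reduced with iBu2AlH (CH2Cl2, −78 °C) to (2E,4S,5E)-6-iodo-2,4-dimethylhepta-2,5-dien-1-ol F5 and oxidised with MnO2 (CH2Cl2, 23 °C). This sets out from 7 and comes back at dienal 8.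

Further compounds
F1 | step 11 | (2E,4S)-2,4-dimethylhex-2-enoyl bromide | CC[C@H](C)/C=C(\C)C(Br)=O
F2 | step 8 | diethyl [1-(4-hydroxy-3,5-dimethyl-2-oxo-2H-pyran-6-yl)ethyl]phosphonate | CCOP(=O)(OCC)C(C)c1oc(=O)c(C)c(O)c1C
F3 | step 8 | 4-hydroxy-6-[(2E,4E,6S,7E)-8-iodo-4,6-dimethylnona-2,4,7-trien-2-yl]-3,5-dimethyl-2H-pyran-2-one | C/C(I)=C\[C@@H](C)/C=C(C)/C=C(\C)c1oc(=O)c(C)c(O)c1C
F4 | step 5 | ethyl (2E,4S,5E)-6-iodo-2,4-dimethylhepta-2,5-dienoate | C/C(I)=C\[C@@H](C)/C=C(\C)C(=O)OCC
F5 | step 5 | (2E,4S,5E)-6-iodo-2,4-dimethylhepta-2,5-dien-1-ol | C/C(I)=C\[C@@H](C)/C=C(\C)CO
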